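**Retrosynthetic overview**
1. Last bond: the C4′ methyl, by enolate methylation of the caged ketone 14 (only one face is open).
2. Key step: the cyclopentane and the bicyclo[2.2.2]octene close together in an intramolecular dearomative para-[4+2] photocycloaddition of the methoxyphthalide ring of 12 with the C8=C12 alkene (bonds C8–C3a′ and C12–C6′), followed by enol ether hydrolysis.
3. 12 comes from ketone 11 (MeTiCl3); 11 comes from deconjugative α-benzylation (C9–C11) of dienone 7 with bromide 10 (two steps from 4-methoxy-3-methylbenzoic acid).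
4. 7 comes from (R)-pulegone, which supplies ring B, C4 with both methyls, and C12: Michael addition at C5, acid lactonisation onto the isopropenyl group (ring A), double dehydrogenation.
5. Ring order: B (bought) → A → arene lactone attached → cyclopentane plus bicyclo[2.2.2]octene (one photochemical step). Stereo relay: pulegone methyl → C5 → C9 → C10 → C8, C3a′, C6′, C4′.

Assumption and labels: the SMILES defines the target. Ring A is O–C4(Me2)–C5–C1H=C2H–C3(=O); ring B is C5–C10; C11 is the CH2 on C9; C12 is the CH2 on C8; primed numbers are phthalide positions (C4′ bears C11, C5′ bears oxygen, C6′ bears methyl, C3a′/C7a′ are the ring-fusion carbons).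

**Step 1**
Reactants: 1 (R)-(+)-pulegone; 2 tert-butyl acrylate
Product: 3 tert-butyl 3-[(1R,4R)-4-methyl-2-oxo-1-(prop-1-en-2-yl)cyclohexyl]propanoate
Conditions: KH, THF, 0 °C to rt; then 2, −78 °C; AcOH
Reagents that add atoms: none
Why: Michael addition of the thermodynamic, fully conjugated dienolate of pulegone through its α-carbon creates the quaternary C5; the acrylate enters axially on the half-chair that keeps the bought methyl equatorial, so the ester chain ends cis to that methyl (about 4:1 expected, minor isomer removed at crystalline 5).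

**Step 2**
Reactants: 3 tert-butyl 3-[(1R,4R)-4-methyl-2-oxo-1-(prop-1-en-2-yl)cyclohexyl]propanoate
Product: 5 (6R,9R)-1,1,9-trimethyl-2-oxaspiro[5.5]undecane-3,7-dione, via carboxylic acid 4 (not isolated)
Conditions: TFA, CH2Cl2, 0 °C to rt
Reagents that add atoms: none
Why: Acidolysis of the tert-butyl ester followed by Markovnikov cation–olefin lactonisation, in which the acid traps the tertiary cation from the protonated isopropenyl group to close ring A; no stereocentre is touched.

**Step 3**
Reactants: 5 (6R,9R)-1,1,9-trimethyl-2-oxaspiro[5.5]undecane-3,7-dione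
Product: 7 (6R)-1,1,9-trimethyl-2-oxaspiro[5.5]undeca-4,8-diene-3,7-dione, via bis-selenide 6 (not isolated)
Conditions: LDA (2.2 equiv), THF, −78 °C; PhSeBr; then H2O2, pyridine, CH2Cl2, 0 °C to rt
Reagents that add atoms: none
Why: Double α-selenenylation and selenoxide syn-elimination (Reich–Sharpless dehydrogenation); C9 is the only enolisable ketone α-position and C2 the only lactone α-position, so one operation gives the ring B enone and the ring A enoate, and the pulegone stereocentre is erased on purpose once it has set C5.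

**Step 4**
Reactants: 8 4-methoxy-3-methylbenzoic acid
Product: 9 5-methoxy-6-methyl-2-benzofuran-1(3H)-one
Conditions: Pd(OAc)2 (10 mol%), K2HPO4, CH2Br2, 140 °C
Reagents that add atoms: dibromomethane, BrCBr
Why: Carboxylate-directed Pd-catalysed ortho-C–H alkylation with CH2Br2 followed by intramolecular SN2 lactonisation; the less hindered ortho C–H (away from the methyl) reacts.

**Step 5**
Reactants: 9 5-methoxy-6-methyl-2-benzofuran-1(3H)-one
Product: 10 4-(bromomethyl)-5-methoxy-6-methyl-2-benzofuran-1(3H)-one
Conditions: (CH2O)n, HBr (33% in AcOH), 60 °C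
Reagents that add atoms: paraformaldehyde (as formaldehyde), C=O; hydrogen bromide, Br
Why: Blanc-type bromomethylation (electrophilic aromatic substitution); C4′ is the only free position ortho to the methoxy group and is meta to the acyl group.

**Step 6**
Reactants: 7 (6R)-1,1,9-trimethyl-2-oxaspiro[5.5]undeca-4,8-diene-3,7-dione; 10 4-(bromomethyl)-5-methoxy-6-methyl-2-benzofuran-1(3H)-one
Product: 11 (6R,8R)-8-[(5-methoxy-6-methyl-1-oxo-1,3-dihydro-2-benzofuran-4-yl)methyl]-1,1-dimethyl-9-methylidene-2-oxaspiro[5.5]undec-4-ene-3,7-dione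
Conditions: LDA (1.05 equiv), THF–DMPU, −78 °C; then 10, −78 to −40 °C
Reagents that add atoms: none
Why: Deconjugative α-alkylation of an extended enolate: with no α′-hydrogen, kinetic γ-deprotonation at the C12 methyl gives the exocyclic dienolate, which is benzylated at C9 with the alkene moving to C8=C12; the bromide enters anti to the pseudo-axial CMe2O arm (C4) of the spiro centre, so C11 is cis to C1.

**Step 7**
Reactants: 11 (6R,8R)-8-[(5-methoxy-6-methyl-1-oxo-1,3-dihydro-2-benzofuran-4-yl)methyl]-1,1-dimethyl-9-methylidene-2-oxaspiro[5.5]undec-4-ene-3,7-dione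
Product: 12 (6S,7R,8R)-7-hydroxy-8-[(5-methoxy-6-methyl-1-oxo-1,3-dihydro-2-benzofuran-4-yl)methyl]-1,1,7-trimethyl-9-methylidene-2-oxaspiro[5.5]undec-4-en-3-one
Conditions: MeTiCl3 (3 equiv, from TiCl4 and Me2Zn), CH2Cl2, −78 to −30 °C
Reagents that add atoms: methyltitanium trichloride, C[Ti](Cl)(Cl)Cl
Why: Reetz methylation: non-basic MeTiCl3 adds to ketones but not to lactones and does not enolise C9; in the chair with C1 and C11 axial (CMe2O equatorial, no allylic 1,3-strain between C11 and C12) the methyl is delivered to the opposite face, giving OH cis to C11 and C1.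

**Step 8**
Reactants: 12 (6S,7R,8R)-7-hydroxy-8-[(5-methoxy-6-methyl-1-oxo-1,3-dihydro-2-benzofuran-4-yl)methyl]-1,1,7-trimethyl-9-methylidene-2-oxaspiro[5.5]undec-4-en-3-one
Product: 14 4′-demethyl-andibenin B, via methyl enol ether 13 (not isolated)
Conditions: hν (300 nm), degassed benzene (2 mM), 20 °C; then 1 M HCl, THF, rt
Reagents that add atoms: water, O
Why: Proposed new method: intramolecular dearomative para-[4+2] photocycloaddition of a donor–acceptor benzene ring (the p-methoxybenzoate chromophore of the phthalide) with an unactivated 1,1-disubstituted alkene held two atoms away; excitation of the arene and exciplex formation lead by 1,5-closure (C8–C3a′, rule of five) and collapse of the biradical at the para carbon (C12–C6′) to the bicyclo[2.2.2]octadiene 13, whose enol ether is hydrolysed on acidic work-up with protonation of C4′ on its only open face; the O–H···OMe hydrogen bond from the C10 hydroxyl holds C8 over C3a′ and not over C5′, the axial C11 on the C9 stereocentre forces bond formation on the C11 face of the alkene (cis-fused cyclopentane, setting C8, C3a′ and C6′), and 13 no longer absorbs at 300 nm whereas an ortho [2+2] adduct (a cyclohexadiene) would be photolabile and revert; closest known reaction type: arene–alkene photocycloaddition (ortho, meta and the rare para mode) and energy-transfer dearomative [4+2] cycloaddition of naphthalenes, not yet shown for a benzene ring with a simple alkene forming a quaternary centre.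

**Step 9**
Reactants: 14 4′-demethyl-andibenin B
Product: 15 andibenin B
Conditions: LiHMDS (2.2 equiv), THF, −78 °C; MeI, −78 to −20 °C
Reagents that add atoms: iodomethane, CI
Why: Enolate C-methylation: C4′ is the only enolisable carbon and, being shared by the bicyclo[2.2.2]octene and the cyclopentane, has a single open face, so the quaternary centre forms with the target configuration; the hindered tertiary lithium alkoxide is not methylated at this temperature.

**Compound list**
1 | (R)-(+)-pulegone | C[C@@H]1CCC(=C(C)C)C(=O)C1 | starting material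
2 | tert-butyl acrylate | C=CC(=O)OC(C)(C)C | starting material
3 | tert-butyl 3-[(1R,4R)-4-methyl-2-oxo-1-(prop-1-en-2-yl)cyclohexyl]propanoate (ester chain cis to ring methyl) | CC(=C)[C@]1(CCC(=O)OC(C)(C)C)CC[C@@H](C)CC1=O | intermediate
4 | 3-[(1R,4R)-4-methyl-2-oxo-1-(prop-1-en-2-yl)cyclohexyl]propanoic acid | CC(=C)[C@]1(CCC(=O)O)CC[C@@H](C)CC1=O | intermediate
5 | (6R,9R)-1,1,9-trimethyl-2-oxaspiro[5.5]undecane-3,7-dione | CC1(C)OC(=O)CC[C@]12CC[C@@H](C)CC2=O | intermediate
6 | 4,8-bis(phenylselanyl) derivative of 5 (epimer mixture at C4 and C8) | CC1(C)OC(=O)C([Se]c3ccccc3)C[C@]12CC[C@@H](C)C([Se]c3ccccc3)C2=O | intermediate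
7 | (6R)-1,1,9-trimethyl-2-oxaspiro[5.5]undeca-4,8-diene-3,7-dione | CC1(C)OC(=O)C=C[C@]12CCC(C)=CC2=O | intermediate
8 | 4-methoxy-3-methylbenzoic acid | COc1ccc(cc1C)C(=O)O | starting material
9 | 5-methoxy-6-methyl-2-benzofuran-1(3H)-one | COc1cc2COC(=O)c2cc1C | intermediate
10 | 4-(bromomethyl)-5-methoxy-6-methyl-2-benzofuran-1(3H)-one | COc1c(CBr)c2COC(=O)c2cc1C | intermediate
11 | (6R,8R)-8-[(5-methoxy-6-methyl-1-oxo-1,3-dihydro-2-benzofuran-4-yl)methyl]-1,1-dimethyl-9-methylidene-2-oxaspiro[5.5]undec-4-ene-3,7-dione (C11 cis to C1) | CC1(C)OC(=O)C=C[C@]12CCC(=C)[C@@H](Cc3c(OC)c(C)cc4C(=O)OCc34)C2=O | intermediate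
12 | (6S,7R,8R)-7-hydroxy-8-[(5-methoxy-6-methyl-1-oxo-1,3-dihydro-2-benzofuran-4-yl)methyl]-1,1,7-trimethyl-9-methylidene-2-oxaspiro[5.5]undec-4-en-3-one (OH cis to C11 and C1) | CC1(C)OC(=O)C=C[C@]12CCC(=C)[C@@H](Cc3c(OC)c(C)cc4C(=O)OCc34)[C@@]2(C)O | intermediate
13 | 4′-demethyl-andibenin B 5′-methyl enol ether (C4′=C5′–OMe, bonds C8–C3a′ and C12–C6′ formed) | CC1(C)OC(=O)C=C[C@]12CC[C@@]13C[C@@]4(C)C=C5C(=O)OC[C@]51C(C[C@H]3[C@@]2(C)O)=C4OC | intermediate
14 | 4′-demethyl-andibenin B (H on C4′ where the target has methyl) | CC1(C)OC(=O)C=C[C@]12CC[C@@]13C[C@@]4(C)C=C5C(=O)OC[C@]51[C@@H](C[C@H]3[C@@]2(C)O)C4=O | intermediate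
15 | andibenin B | CC1(C)OC(=O)C=C[C@]12CC[C@@]13C[C@@]4(C)C=C5C(=O)OC[C@]51[C@@](C)(C[C@H]3[C@@]2(C)O)C4=O | target

**Step count**
Total: 9 steps. Longest linear sequence: 7 steps (1, 2, 3, 6, 7, 8, 9).

**Three steps most likely to fail**

Step 8 (the new photocycloaddition). The risks are mode selectivity (ortho [2+2] against para [4+2]), addition across C5′/C7a′ instead of C3a′/C6′, and low quantum yield. The fallback uses known chemistry, sets out from 11 and returns at 14. BCl3 with n-Bu4NI (CH2Cl2, −78 to 0 °C) cleaves the aryl methyl ether to the phenol ketone F4. MeTiCl3 then gives the phenol carbinol F5. Wessely oxidation with Pb(OAc)4 in AcOH gives the ortho-quinol acetate F6, formed together with its C4′ epimer and the C6′ regioisomer. Heating in toluene at 90 °C lets only F6 undergo the thermal intramolecular Diels–Alder reaction to the acetoxy cycloadduct F7. SmI2 (THF–MeOH, −78 °C) removes the acetoxy group to give 14 and reduces the unreacted quinol acetates back to F5, which is recycled. The statistical ceiling is about 25% per pass.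

Step 6 (deconjugative benzylation). The risks are γ-deprotonation at C7 instead of C12 (endocyclic dienolate), reconjugation of the product, and the facial selectivity at C9. The fallback sets out from 7 and returns at 11. TBSOTf and Et3N (CH2Cl2, −78 °C) give the silyl dienol ethers; the exocyclic tert-butyldimethylsilyl dienol ether F1 is separated, and the endocyclic isomer is hydrolysed back to 7. F1 is then alkylated with 10 under fluoride release of the enolate (benzyltrimethylammonium fluoride, THF, −78 to 0 °C), which can only give the C8=C12 isomer.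

Step 7 (methyl addition). The risks are slow addition to a ketone flanked by a quaternary and a tertiary carbon, and the facial selectivity at C10. The fallback sets out from 11 and returns at 12. Corey–Chaykovsky epoxidation with dimethylsulfonium methylide (Me3SI, KHMDS, THF, −78 °C) gives the spiro-epoxide F2. MgI2 (Et2O, −40 °C) opens it at the primary carbon to the iodohydrin F3. Radical deiodination (Bu3SnH, AIBN, toluene, 80 °C) gives 12. If the wrong C10 epimer is the problem, the reversible sulfoxonium ylide (Me3S(O)I, NaH, DMSO) delivers the CH2 group from the other face.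

**Further compounds**
F1 | step 6 | exocyclic tert-butyldimethylsilyl dienol ether of 7 | CC1(C)OC(=O)C=C[C@]12CCC(=C)C=C2O[Si](C)(C)C(C)(C)C
F2 | step 7 | spiro-epoxide of 11 at C10 (epoxide oxygen cis to C11) | CC1(C)OC(=O)C=C[C@]12CCC(=C)[C@@H](Cc3c(OC)c(C)cc4C(=O)OCc34)[C@]25CO5
F3 | step 7 | iodohydrin (C10 bearing CH2I and OH) | CC1(C)OC(=O)C=C[C@]12CCC(=C)[C@@H](Cc3c(OC)c(C)cc4C(=O)OCc34)[C@@]2(CI)O
F4 | step 8 | phenol ketone (O-demethylated 11) | CC1(C)OC(=O)C=C[C@]12CCC(=C)[C@@H](Cc3c(O)c(C)cc4C(=O)OCc34)C2=O
F5 | step 8 | phenol carbinol (O-demethylated 12) | CC1(C)OC(=O)C=C[C@]12CCC(=C)[C@@H](Cc3c(O)c(C)cc4C(=O)OCc34)[C@@]2(C)O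
F6 | step 8 | ortho-quinol acetate (4′-acetoxy-cyclohexa-2,4-dienone, productive C4′ epimer) | CC1(C)OC(=O)C=C[C@]12CCC(=C)[C@@H](C[C@@]3(OC(C)=O)C(=O)C(C)=CC4=C3COC4=O)[C@@]2(C)O
F7 | step 8 | 4′-acetoxy-4′-demethyl-andibenin B (acetoxy cycloadduct) | CC1(C)OC(=O)C=C[C@]12CC[C@@]13C[C@@]4(C)C=C5C(=O)OC[C@]51[C@@](OC(C)=O)(C[C@H]3[C@@]2(C)O)C4=O
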